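**Retrosynthetic overview**

- The plan rests on ring A (C1 methyl, C2 arylethynyl, C3 carrying the quinone methide carbon C7, C4 hydroxyphenyl, C5–H, C6–H). Its C2 arylethynyl group is read as the untouched half of a 1,3-diyne, and C4–C5–C6–C1 as a 1-aryl-pent-1-en-3-yne.
- The target is traced back to a tetra-O-methyl triarylcarbinol (global demethylation with loss of water), and that to a methyl benzoate with ring A complete (two aryl additions at the ester carbon, which becomes C7).
- The benzoate is disconnected at C3–C4 and C1–C2 into an (E)-anisyl pentenyne and a methyl 5-anisylpenta-2,4-diynoate, joined by a zerovalent palladium [4+2] cross-benzannulation. Ring A is the only ring formed; all other rings are bought as anisole units.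
- The enyne comes from 4-methoxycinnamic acid (bromodecarboxylation, Sonogashira coupling with propyne). The diynoate comes from 4-ethynylanisole (Cadiot–Chodkiewicz coupling with a silyl bromoalkyne, desilylation, carbomethoxylation).

Key step: step 6

Remark on the chemistry: the hydrogen that migrates in the aromatising step of the benzannulation is taken to be the alkene hydrogen cis to the alkynyl group, which ends up pseudo-axial in the cycloadduct, so the enyne is made as the (E) isomer.

**Route**

Step 1
Reactants: 1 4-methoxycinnamic acid ((E)-3-(4-methoxyphenyl)prop-2-enoic acid)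
Product: 2 (E)-1-(2-bromoethenyl)-4-methoxybenzene
Conditions: NBS, LiOAc (cat.), MeCN–H2O, rt
Reagents that add atoms: N-bromosuccinimide, O=C1CCC(=O)N1Br
Why: Catalytic Hunsdiecker-type bromodecarboxylation, in which the electron-rich cinnamate is brominated at the α-carbon and loses CO2 through a benzylic cation or β-lactone in an anti sense, which should give the (E)-bromoalkene whose geometry is carried into the enyne.

Step 2
Reactants: 2 (E)-1-(2-bromoethenyl)-4-methoxybenzene; 3 propyne
Product: 4 (E)-1-methoxy-4-(pent-1-en-3-yn-1-yl)benzene
Conditions: propyne (THF solution), PdCl2(PPh3)2 (cat.), CuI (cat.), Et3N, THF, rt, sealed vessel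
Reagents that add atoms: none
Why: Sonogashira coupling of an alkenyl bromide with a terminal alkyne proceeds with retention of alkene geometry and should deliver the (E)-enyne directly.

Step 3
Reactants: 5 4-ethynylanisole (1-ethynyl-4-methoxybenzene); 6 (bromoethynyl)tri(propan-2-yl)silane
Product: 7 [4-(4-methoxyphenyl)buta-1,3-diyn-1-yl]tri(propan-2-yl)silane
Conditions: CuCl (cat.), NH2OH·HCl, n-BuNH2, H2O–CH2Cl2, 0 °C to rt
Reagents that add atoms: none
Why: Cadiot–Chodkiewicz heterocoupling of the copper acetylide of 5 with a bulky silyl bromoalkyne is reliable, and it keeps the ester out of the amine medium, where a propiolate ester would suffer aza-Michael addition.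

Step 4
Reactants: 7 [4-(4-methoxyphenyl)buta-1,3-diyn-1-yl]tri(propan-2-yl)silane
Product: 8 1-(buta-1,3-diyn-1-yl)-4-methoxybenzene
Conditions: Bu4NF, wet THF, 0 °C; short silica plug, used at once
Reagents that add atoms: none
Why: Fluoride-induced protodesilylation of an alkynylsilane is fast at 0 °C, and immediate use of the terminal diyne in solution should avoid its decomposition.

Step 5
Reactants: 8 1-(buta-1,3-diyn-1-yl)-4-methoxybenzene
Product: 10 methyl 5-(4-methoxyphenyl)penta-2,4-diynoate, via lithium diynide 9 (not isolated)
Conditions: n-BuLi, THF, −78 °C; then ClCO2Me, −78 to 0 °C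
Reagents that add atoms: methyl chloroformate, COC(=O)Cl
Why: Deprotonation of the terminal diyne and C-acylation of the lithium acetylide with a chloroformate is the standard entry to 2,4-diynoates, and the low temperature with excess electrophile should suppress conjugate addition to the product.

Step 6
Reactants: 4 (E)-1-methoxy-4-(pent-1-en-3-yn-1-yl)benzene; 10 methyl 5-(4-methoxyphenyl)penta-2,4-diynoate
Product: 12 methyl 6-(4-methoxyphenyl)-2-[(4-methoxyphenyl)ethynyl]-3-methylbenzoate, via cyclic allene cycloadduct 11 (not isolated)
Conditions: Pd(PPh3)4 (5 mol%), THF, 65 °C, slow addition of 10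
Reagents that add atoms: none
Why: Zerovalent palladium binds enyne 4 and the ester-bearing triple bond of 10 and couples them in a formal [4+2] sense (oxidative cyclisation through a propargyl/allenyl palladacycle, then reductive elimination), forming the C3–C4 and C1–C2 bonds of ring A and giving the palladium-bound six-membered cyclic allene 11; palladium-mediated transfer of the hydrogen on ring carbon C4 (the one cis to the alkynyl unit in the (E)-enyne) to the central allene carbon C6 then aromatises the ring, so no oxidant or leaving group is needed. The closest known reaction type is the Pd(PPh3)4-catalysed cross-benzannulation of conjugated enynes with conjugated diynes, which leaves the second triple bond as an alkynyl substituent. Ring A is closed by an intermolecular [4+2] annulation with four carbons from the enyne (C4, C5, C6, C1) and two from one triple bond of the diyne (C3, C2), and no stereocentre remains because the sp3 carbon of 11 is erased on aromatisation. The first selectivity needed is that the ynoate triple bond and not the aryl-capped one acts as the two-carbon partner, which its lower LUMO, its stronger back-bonding to zerovalent palladium and the lesser crowding of the product (an ester, not a second aryl group, beside the C4 aryl) should secure. The second is that the spare arylethynyl group ends beside the methyl-bearing C1, which is the intrinsic orientation of this benzannulation and is reinforced here by polar matching of the nucleophilic methyl-substituted enyne terminus with the β-carbon of the ynoate. Slow addition of 10 limits phosphine-initiated oligomerisation of the diynoate, and the internal methyl alkyne of 4 is a poor two-carbon partner, so self-annulation of the enyne should not compete.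

Step 7
Reactants: 12 methyl 6-(4-methoxyphenyl)-2-[(4-methoxyphenyl)ethynyl]-3-methylbenzoate
Product: 14 {6-(4-methoxyphenyl)-2-[(4-methoxyphenyl)ethynyl]-3-methylphenyl}bis(4-methoxyphenyl)methanol, via diaryl ketone 13 (not isolated)
Conditions: 4-BrC6H4OMe, n-BuLi, THF, −78 °C; then 12, −78 °C to rt; H2O
Reagents that add atoms: 4-methoxyphenyllithium, [Li]c1ccc(OC)cc1 (formed in the flask from 4-bromoanisole, COc1ccc(Br)cc1)
Why: Double addition of an aryllithium to a methyl ester (acyl substitution to ketone 13, then 1,2-addition) should succeed with an excess of the small, reactive nucleophile despite the two ortho substituents, while the diarylalkyne and the methyl ethers are inert.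

Step 8
Reactants: 14 {6-(4-methoxyphenyl)-2-[(4-methoxyphenyl)ethynyl]-3-methylphenyl}bis(4-methoxyphenyl)methanol
Product: 16 selaginellin U, via triarylmethylium bromide 15 (not isolated)
Conditions: BBr3, CH2Cl2, −78 to 0 °C; then H2O
Reagents that add atoms: none
Why: Lewis acid O-demethylation with BBr3 cleaves the four aryl methyl ethers and ionises the carbinol to the stabilised triarylmethylium ion 15, which on hydrolytic work-up loses a proton from a para-hydroxyl group to give the quinone methide; the cyclohexadienone is symmetric, so no alkene isomer or stereocentre arises.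

**Compound list**

1 | 4-methoxycinnamic acid | COc1ccc(/C=C/C(=O)O)cc1 | starting material
2 | (E)-1-(2-bromoethenyl)-4-methoxybenzene | COc1ccc(/C=C/Br)cc1 | intermediate
3 | propyne | CC#C | starting material
4 | (E)-1-methoxy-4-(pent-1-en-3-yn-1-yl)benzene | CC#C/C=C/c1ccc(OC)cc1 | intermediate
5 | 4-ethynylanisole | C#Cc1ccc(OC)cc1 | starting material
6 | (bromoethynyl)tri(propan-2-yl)silane | BrC#C[Si](C(C)C)(C(C)C)C(C)C | starting material
7 | [4-(4-methoxyphenyl)buta-1,3-diyn-1-yl]tri(propan-2-yl)silane | COc1ccc(C#CC#C[Si](C(C)C)(C(C)C)C(C)C)cc1 | intermediate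
8 | 1-(buta-1,3-diyn-1-yl)-4-methoxybenzene | C#CC#Cc1ccc(OC)cc1 | intermediate
9 | lithium 4-(4-methoxyphenyl)buta-1,3-diyn-1-ide | [Li]C#CC#Cc1ccc(OC)cc1 | intermediate (not isolated)
10 | methyl 5-(4-methoxyphenyl)penta-2,4-diynoate | COC(=O)C#CC#Cc1ccc(OC)cc1 | intermediate
11 | methyl 6-(4-methoxyphenyl)-2-[(4-methoxyphenyl)ethynyl]-3-methylcyclohexa-1,3,4-triene-1-carboxylate (palladium-bound cyclic allene, racemic, drawn as the free ligand) | COC(=O)C1=C(C#Cc2ccc(OC)cc2)C(C)=C=CC1c1ccc(OC)cc1 | intermediate (not isolated)
12 | methyl 6-(4-methoxyphenyl)-2-[(4-methoxyphenyl)ethynyl]-3-methylbenzoate | COC(=O)c1c(-c2ccc(OC)cc2)ccc(C)c1C#Cc1ccc(OC)cc1 | intermediate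
13 | (4-methoxyphenyl){6-(4-methoxyphenyl)-2-[(4-methoxyphenyl)ethynyl]-3-methylphenyl}methanone | COc1ccc(cc1)C(=O)c1c(-c2ccc(OC)cc2)ccc(C)c1C#Cc1ccc(OC)cc1 | intermediate (not isolated)
14 | {6-(4-methoxyphenyl)-2-[(4-methoxyphenyl)ethynyl]-3-methylphenyl}bis(4-methoxyphenyl)methanol | COc1ccc(cc1)C(O)(c1ccc(OC)cc1)c1c(-c2ccc(OC)cc2)ccc(C)c1C#Cc1ccc(OC)cc1 | intermediate
15 | {6-(4-hydroxyphenyl)-2-[(4-hydroxyphenyl)ethynyl]-3-methylphenyl}bis(4-hydroxyphenyl)methylium bromide | Cc1ccc(-c2ccc(O)cc2)c([C+](c2ccc(O)cc2)c2ccc(O)cc2)c1C#Cc1ccc(O)cc1.[Br-] | intermediate (not isolated)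
16 | selaginellin U, 4-[{4'-hydroxy-3-[(4-hydroxyphenyl)ethynyl]-4-methyl-[1,1'-biphenyl]-2-yl}(4-hydroxyphenyl)methylidene]cyclohexa-2,5-dien-1-one | Cc1ccc(-c2ccc(O)cc2)c(C(=C2C=CC(=O)C=C2)c2ccc(O)cc2)c1C#Cc1ccc(O)cc1 | target

**Step count**

Total steps: 8. Longest linear sequence: 6 steps (5 → 7 → 8 → 10 → 12 → 14 → 16; steps 3, 4, 5, 6, 7, 8).

**Steps most likely to fail**

Step 6. The catalyst may engage the aryl-capped triple bond of 10 or deliver the spare alkynyl group to the wrong ring position. Free phosphine may start oligomerisation of the diynoate. The hydrogen transfer that aromatises 11 may fail to turn over. The fallback builds ring A's substitution pattern by cross-coupling on a preformed arene; it sets out from 5 and comes back at 12. Commercial 2-bromo-4-chlorotoluene would be deprotonated between the two halogens with LiN(i-Pr)2 in THF at −78 °C and trapped with methyl chloroformate to give methyl 2-bromo-6-chloro-3-methylbenzoate F1. Sonogashira coupling of 5 at the C–Br bond of F1 (PdCl2(PPh3)2, CuI, Et3N, DMF, 70 °C) should give methyl 6-chloro-2-[(4-methoxyphenyl)ethynyl]-3-methylbenzoate F2, the C–Cl bond being inert under these conditions. Suzuki–Miyaura coupling of F2 with 4-methoxyphenylboronic acid (Pd(OAc)2, SPhos, K3PO4, toluene–H2O, 100 °C) would then give 12.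

Step 7. Acyl substitution at the doubly ortho-substituted ester may stall because the tetrahedral intermediate is too crowded to form, or the sequence may stop after the first addition. The fallback replaces the acyl substitution by a hydride/oxidation sequence; it sets out from 12 and comes back at ketone 13, which is then taken on to 14. Reduction of 12 with i-Bu2AlH (CH2Cl2, −78 to 0 °C) should give {6-(4-methoxyphenyl)-2-[(4-methoxyphenyl)ethynyl]-3-methylphenyl}methanol F3. Dess–Martin oxidation would give 6-(4-methoxyphenyl)-2-[(4-methoxyphenyl)ethynyl]-3-methylbenzaldehyde F4. Addition of 4-MeOC6H4MgBr to the unhindered aldehyde would give racemic (4-methoxyphenyl){6-(4-methoxyphenyl)-2-[(4-methoxyphenyl)ethynyl]-3-methylphenyl}methanol F5. A second Dess–Martin oxidation gives isolated ketone 13, and a single addition of 4-methoxyphenyllithium (premixed with anhydrous CeCl3 if enolisation-free activation is needed) gives 14.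

Step 8. BBr3 or the HBr it releases may add across the diarylalkyne. The triarylmethylium ion may also close onto the neighbouring C4 aryl ring in a Friedel–Crafts sense (fluorene formation) before hydrolysis. The fallback removes the methyl groups under basic, non-ionising conditions; it sets out from 14 and comes back at 16. Heating 14 with excess MeMgI as a solvent-free melt at 160 °C, then aqueous NH4Cl, should give {6-(4-hydroxyphenyl)-2-[(4-hydroxyphenyl)ethynyl]-3-methylphenyl}bis(4-hydroxyphenyl)methanol F6, the carbinol being held as its magnesium alkoxide throughout. Brief treatment of F6 with catalytic HCl in acetone at rt would then dehydrate it to 16.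

**Further compounds**

F1 | step 6 | methyl 2-bromo-6-chloro-3-methylbenzoate | COC(=O)c1c(Cl)ccc(C)c1Br
F2 | step 6 | methyl 6-chloro-2-[(4-methoxyphenyl)ethynyl]-3-methylbenzoate | COC(=O)c1c(Cl)ccc(C)c1C#Cc1ccc(OC)cc1
F3 | step 7 | {6-(4-methoxyphenyl)-2-[(4-methoxyphenyl)ethynyl]-3-methylphenyl}methanol | OCc1c(-c2ccc(OC)cc2)ccc(C)c1C#Cc1ccc(OC)cc1
F4 | step 7 | 6-(4-methoxyphenyl)-2-[(4-methoxyphenyl)ethynyl]-3-methylbenzaldehyde | O=Cc1c(-c2ccc(OC)cc2)ccc(C)c1C#Cc1ccc(OC)cc1
F5 | step 7 | (4-methoxyphenyl){6-(4-methoxyphenyl)-2-[(4-methoxyphenyl)ethynyl]-3-methylphenyl}methanol (racemic) | COc1ccc(cc1)C(O)c1c(-c2ccc(OC)cc2)ccc(C)c1C#Cc1ccc(OC)cc1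
F6 | step 8 | {6-(4-hydroxyphenyl)-2-[(4-hydroxyphenyl)ethynyl]-3-methylphenyl}bis(4-hydroxyphenyl)methanol | OC(c1ccc(O)cc1)(c1ccc(O)cc1)c1c(-c2ccc(O)cc2)ccc(C)c1C#Cc1ccc(O)cc1
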